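## Retrosynthetic overview

1. Numbering follows shikimic acid: C1 carries the ester carbon C7, C2 is the alkene CH, C3 bears OAc, C4 bears O-propanoyl, C5 bears O-(R)-2-methylbutanoyl, and C6 is CH2. The O4 and O3 esters are removed first. They are told apart through a 3,4-orthoacetate on the cis-diol 15.
2. The key disconnection is the C3–C4 bond of the cis-glycol in the cyclohexene ring, which leads to the acyclic dialdehyde 12. Two formyl carbons of like polarity are joined by reductive polarity reversal at C3 (CrCl2/Me3SiCl). This closes the only ring and sets C3 and C4.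
3. The enabling feature is that C3 is allylic to the ring alkene C1=C2, which carries C7. In the open form, C3–C2=C1–C7 is therefore a 4-oxobut-2-enoate, the only group that divalent chromium reduces. After two electrons and O-silylation, C3 is the γ-carbon of an ester dienolate placed to close a six-membered ring on formyl C4. C5, already carrying its final ester, is the only ring stereocentre in the precursor.
4. Dialdehyde 12 comes from (S)-glyceraldehyde acetonide (C5, C4), methyl 2-(bromomethyl)acrylate (C6, C1, C7), a formyl ylide (C2, C3) and (R)-2-methylbutanoic acid. The sequence is Barbier addition, esterification, ozonolysis, Wittig olefination and periodate cleavage.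

Key step: step 6

Assumption: "shikimate" in the names means the natural series (O3/O4 cis, O4/O5 trans; 3R,4S,5R in the target), and 1 and 5 are bought as single enantiomers.

## Route

Step 1
Reactants: 1 (S)-2,2-dimethyl-1,3-dioxolane-4-carbaldehyde; 2 methyl 2-(bromomethyl)acrylate
Product: 4 methyl (4R)-4-[(4S)-2,2-dimethyl-1,3-dioxolan-4-yl]-4-hydroxy-2-methylidenebutanoate, via allylzinc bromide 3 (not isolated)
Conditions: Zn dust, THF/sat. aq NH4Cl, 0 °C to rt
Reagents that add atoms: none
Why: In this aqueous zinc Barbier allylation the allylzinc 3 should add to the α-alkoxy aldehyde in the polar Felkin–Anh sense, which sets C5 as the anti (4R) alcohol, and the minor syn isomer is removed by chromatography.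

Step 2
Reactants: 4 methyl (4R)-4-[(4S)-2,2-dimethyl-1,3-dioxolan-4-yl]-4-hydroxy-2-methylidenebutanoate; 5 (R)-2-methylbutanoic acid
Product: 6 methyl (4R)-4-[(4S)-2,2-dimethyl-1,3-dioxolan-4-yl]-2-methylidene-4-{[(2R)-2-methylbutanoyl]oxy}butanoate
Conditions: DIC, DMAP (cat.), CH2Cl2, 0 °C
Reagents that add atoms: none
Why: Steglich esterification at low temperature should outrun lactonisation of the γ-hydroxy ester and touches none of the existing stereocentres.

Step 3
Reactants: 6 methyl (4R)-4-[(4S)-2,2-dimethyl-1,3-dioxolan-4-yl]-2-methylidene-4-{[(2R)-2-methylbutanoyl]oxy}butanoate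
Product: 8 methyl (4R)-4-[(4S)-2,2-dimethyl-1,3-dioxolan-4-yl]-4-{[(2R)-2-methylbutanoyl]oxy}-2-oxobutanoate, via ozonide 7 (not isolated)
Conditions: O3, CH2Cl2, −78 °C; then Me2S, −78 °C to rt
Reagents that add atoms: ozone, [O-][O+]=O
Why: Ozonolysis with reductive work-up of a 2-substituted acrylate is the standard entry to α-keto esters, and no other alkene is present.

Step 4
Reactants: 8 methyl (4R)-4-[(4S)-2,2-dimethyl-1,3-dioxolan-4-yl]-4-{[(2R)-2-methylbutanoyl]oxy}-2-oxobutanoate; 9 (triphenylphosphoranylidene)acetaldehyde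
Product: 10 methyl (2E)-2-[(2R)-2-[(4S)-2,2-dimethyl-1,3-dioxolan-4-yl]-2-{[(2R)-2-methylbutanoyl]oxy}ethyl]-4-oxobut-2-enoate
Conditions: toluene, rt to 40 °C
Reagents that add atoms: none
Why: In this Wittig olefination with a stabilised formyl ylide the activated keto group of the α-keto ester reacts under neutral conditions, and the formyl group should end up trans to the ester (E), a geometry on which step 6 does not depend.

Step 5
Reactants: 10 methyl (2E)-2-[(2R)-2-[(4S)-2,2-dimethyl-1,3-dioxolan-4-yl]-2-{[(2R)-2-methylbutanoyl]oxy}ethyl]-4-oxobut-2-enoate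
Product: 12 methyl (2E)-2-[(2R)-2-{[(2R)-2-methylbutanoyl]oxy}-3-oxopropyl]-4-oxobut-2-enoate, via diol 11 (not isolated)
Conditions: H5IO6, EtOAc, 0 °C to rt; used crude
Reagents that add atoms: none
Why: Periodic acid hydrolyses the terminal acetonide and cleaves the freed glycol in the same flask (Malaprade cleavage) under non-basic conditions, so the C5 stereocentre next to the new aldehyde should not epimerise.

Step 6
Reactants: 12 methyl (2E)-2-[(2R)-2-{[(2R)-2-methylbutanoyl]oxy}-3-oxopropyl]-4-oxobut-2-enoate
Product: 15 methyl 5-O-[(2R)-2-methylbutanoyl]shikimate, via chromium dienolate 13 (not isolated), via bis-silyl ether 14 (not isolated)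
Conditions: CrCl2 (excess), Me3SiCl, DMF, 0 °C to rt, slow addition of 12 (high dilution); then aq citric acid, THF
Reagents that add atoms: none
Why: Proposed new method: CrCl2 gives one electron to the 4-oxobut-2-enoate of 12, Me3SiCl caps the oxygen on C3, a second CrCl2 takes up the C1 radical, and in the resulting γ-silyloxy dienolate 13 of trivalent chromium the former formyl carbon C3 is the nucleophilic γ-terminus that adds to the chromium-bound C4 aldehyde before Me3SiCl frees the alkoxide as 14 and citric acid strips both silyl groups. The closest known reaction type is the CrCl2/R3SiCl pinacol-type cross-coupling of enals or enones with aldehydes through γ-silyloxyallylchromium reagents (also known intramolecularly), together with the γ-selective vinylogous aldol addition of oxygen-bearing dienolates such as 2-silyloxyfurans; new are the ester on the allyl terminus and a closure that leaves the allyl unit inside the ring. The cyclohexene ring closes 6-(enolendo)-exo-trig, whereas attack through C1 would need a cyclobutane, so ring size secures the γ-regioselectivity. C3: the s-trans enal is reduced to the (E)-silyl enol ether, which places O3 on the outside of the folded C6–C1–C2–C3 chain, and the chromium on the dienolate face holds the aldehyde oxygen turned back over C2 and gauche to O3, so that O3 and O4 should come out cis. C4: the stereocentre C5 controls the aldehyde face, because the non-chelating acyloxy C5–O bond stands anti to the C4=O dipole and the C6 tether then lets C3 reach only the face that puts O4 trans to O5. The step needs one aldehyde to be reduced and the other to stay an acceptor, which the conjugation of C3 with C1=C2 and the ester secures because CrCl2 does not reduce saturated aldehydes (so the α-acyloxy group at C5 is not expelled), and rotation about C1–C2 in 13 makes the alkene geometry of 12 irrelevant.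

Step 7
Reactants: 15 methyl 5-O-[(2R)-2-methylbutanoyl]shikimate
Product: 17 methyl 3-O-acetyl-5-O-[(2R)-2-methylbutanoyl]shikimate, via orthoester 16 (not isolated)
Conditions: MeC(OMe)3, CSA (cat.), CH2Cl2, rt; then 80% aq AcOH, 0 °C to rt
Reagents that add atoms: trimethyl orthoacetate, COC(C)(OC)OC; water, O
Why: Cyclic orthoester formation on the cis-diol is followed by kinetically controlled acid hydrolysis, which by the stereoelectronic rule known from pyranoside orthoesters should leave the ester on the pseudoaxial O3 and free the equatorial O4.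

Step 8
Reactants: 17 methyl 3-O-acetyl-5-O-[(2R)-2-methylbutanoyl]shikimate
Product: 18 methyl (3R,4S,5R)-3-acetoxy-5-{[(2R)-2-methylbutanoyl]oxy}-4-(propanoyloxy)cyclohex-1-ene-1-carboxylate
Conditions: (EtCO)2O, pyridine, DMAP (cat.), CH2Cl2, 0 °C
Reagents that add atoms: propanoic anhydride, CCC(=O)OC(=O)CC
Why: DMAP-catalysed acylation of the one remaining secondary alcohol at low temperature should be faster than acetyl migration and creates no stereocentre.

## Compound list

1 | (S)-2,2-dimethyl-1,3-dioxolane-4-carbaldehyde | O=C[C@@H]1COC(C)(C)O1 | starting material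
2 | methyl 2-(bromomethyl)acrylate | C=C(CBr)C(=O)OC | starting material
3 | [2-(methoxycarbonyl)allyl]zinc bromide | C=C(C[Zn]Br)C(=O)OC | intermediate
4 | methyl (4R)-4-[(4S)-2,2-dimethyl-1,3-dioxolan-4-yl]-4-hydroxy-2-methylidenebutanoate | C=C(C(=O)OC)C[C@H]([C@@H]1COC(C)(C)O1)O | intermediate
5 | (R)-2-methylbutanoic acid | CC[C@@H](C)C(=O)O | starting material
6 | methyl (4R)-4-[(4S)-2,2-dimethyl-1,3-dioxolan-4-yl]-2-methylidene-4-{[(2R)-2-methylbutanoyl]oxy}butanoate | C=C(C(=O)OC)C[C@H]([C@@H]1COC(C)(C)O1)OC(=O)[C@H](C)CC | intermediate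
7 | 1,2,4-trioxolane (ozonide) of 6, quaternary ring carbon unassigned | COC(=O)C1(C[C@H]([C@@H]2COC(C)(C)O2)OC(=O)[C@H](C)CC)OCOO1 | intermediate
8 | methyl (4R)-4-[(4S)-2,2-dimethyl-1,3-dioxolan-4-yl]-4-{[(2R)-2-methylbutanoyl]oxy}-2-oxobutanoate | COC(=O)C(=O)C[C@H]([C@@H]1COC(C)(C)O1)OC(=O)[C@H](C)CC | intermediate
9 | (triphenylphosphoranylidene)acetaldehyde | O=CC=P(c1ccccc1)(c1ccccc1)c1ccccc1 | starting material
10 | methyl (2E)-2-[(2R)-2-[(4S)-2,2-dimethyl-1,3-dioxolan-4-yl]-2-{[(2R)-2-methylbutanoyl]oxy}ethyl]-4-oxobut-2-enoate | COC(=O)/C(C[C@H]([C@@H]1COC(C)(C)O1)OC(=O)[C@H](C)CC)=C/C=O | intermediate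
11 | methyl (2E)-2-[(2R,3S)-3,4-dihydroxy-2-{[(2R)-2-methylbutanoyl]oxy}butyl]-4-oxobut-2-enoate | COC(=O)/C(C[C@H]([C@@H](O)CO)OC(=O)[C@H](C)CC)=C/C=O | intermediate
12 | methyl (2E)-2-[(2R)-2-{[(2R)-2-methylbutanoyl]oxy}-3-oxopropyl]-4-oxobut-2-enoate | COC(=O)/C(C[C@H](C=O)OC(=O)[C@H](C)CC)=C/C=O | intermediate
13 | dichlorochromium dienolate (trivalent chromium) of the (E)-γ-trimethylsilyloxy dienoate, formyl C4 still free | COC(O[Cr](Cl)Cl)=C(C[C@H](C=O)OC(=O)[C@H](C)CC)/C=C/O[Si](C)(C)C | intermediate
14 | methyl 3,4-bis-O-(trimethylsilyl)-5-O-[(2R)-2-methylbutanoyl]shikimate | C[Si](C)(C)O[C@@H]1[C@H](O[Si](C)(C)C)C=C(C(=O)OC)C[C@H]1OC(=O)[C@H](C)CC | intermediate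
15 | methyl 5-O-[(2R)-2-methylbutanoyl]shikimate | O[C@@H]1[C@H](O)C=C(C(=O)OC)C[C@H]1OC(=O)[C@H](C)CC | intermediate
16 | methyl 3,4-O-(1-methoxyethylidene)-5-O-[(2R)-2-methylbutanoyl]shikimate, orthoester carbon unassigned | CC1(OC)O[C@@H]2[C@H](O1)C=C(C(=O)OC)C[C@H]2OC(=O)[C@H](C)CC | intermediate
17 | methyl 3-O-acetyl-5-O-[(2R)-2-methylbutanoyl]shikimate | O[C@@H]1[C@H](OC(C)=O)C=C(C(=O)OC)C[C@H]1OC(=O)[C@H](C)CC | intermediate
18 | methyl (3R,4S,5R)-3-acetoxy-5-{[(2R)-2-methylbutanoyl]oxy}-4-(propanoyloxy)cyclohex-1-ene-1-carboxylate | CCC(=O)O[C@@H]1[C@H](OC(C)=O)C=C(C(=O)OC)C[C@H]1OC(=O)[C@H](C)CC | target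

## Step count and risks

Total step count: 8
Longest linear sequence: 8 steps (1 or 2 to 18)

**Step 6 (proposed new method).**
- The dienolate may be protonated or may couple between molecules faster than it closes.
- The two faces of the C4 aldehyde may be poorly differentiated, which would erode the O4/O5 trans relationship.
- The fallback sets out from 12 and uses known chemistry only.
- Both formyl groups are methylenated under non-basic conditions (Zn, CH2Br2, TiCl4, THF/CH2Cl2) to the triene methyl (2E)-2-[(2R)-2-{[(2R)-2-methylbutanoyl]oxy}but-3-en-1-yl]penta-2,4-dienoate F1.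
- Ring-closing metathesis (second-generation Grubbs catalyst, CH2Cl2, 40 °C) then forms the same C3–C4 bond as an alkene, giving methyl (5R)-5-{[(2R)-2-methylbutanoyl]oxy}cyclohexa-1,3-diene-1-carboxylate F2.
- Dihydroxylation with OsO4 (cat.) and NMO should take the electron-richer C3=C4 alkene from the face opposite the C5 ester, and the route is rejoined at 15.

**Step 4.**
- The new enal may be olefinated a second time.
- The ylide may act as a base and trigger β-elimination of the C5 acyloxy group from the keto ester.
- The fallback sets out from 8.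
- Wittig reaction with S-ethyl 2-(triphenylphosphoranylidene)ethanethioate (CH2Cl2, rt) gives a product that cannot react further, the thioester methyl (2E)-2-[(2R)-2-[(4S)-2,2-dimethyl-1,3-dioxolan-4-yl]-2-{[(2R)-2-methylbutanoyl]oxy}ethyl]-4-(ethylsulfanyl)-4-oxobut-2-enoate F3.
- Fukuyama reduction (Et3SiH, Pd/C, acetone) then delivers the aldehyde, and the route is rejoined at 10.

**Step 7.**
- Regiocontrol may be lost when the orthoester opens.
- The acetyl group may migrate from O3 to O4 before step 8.
- The fallback sets out from 15 and reverses the order of acylation.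
- Catalysis by 2-aminoethyl diphenylborinate (EtCOCl, iPr2NEt, MeCN, rt) activates the cis-diol as a borinate and should acylate its equatorial O4, giving methyl 5-O-[(2R)-2-methylbutanoyl]-4-O-propanoylshikimate F4.
- Acetylation of the remaining O3 (Ac2O, pyridine) rejoins the route at 18.

## Further compounds

F1 | step 6 | methyl (2E)-2-[(2R)-2-{[(2R)-2-methylbutanoyl]oxy}but-3-en-1-yl]penta-2,4-dienoate | COC(=O)/C(C[C@H](C=C)OC(=O)[C@H](C)CC)=C/C=C
F2 | step 6 | methyl (5R)-5-{[(2R)-2-methylbutanoyl]oxy}cyclohexa-1,3-diene-1-carboxylate | C1=CC=C(C(=O)OC)C[C@H]1OC(=O)[C@H](C)CC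
F3 | step 4 | methyl (2E)-2-[(2R)-2-[(4S)-2,2-dimethyl-1,3-dioxolan-4-yl]-2-{[(2R)-2-methylbutanoyl]oxy}ethyl]-4-(ethylsulfanyl)-4-oxobut-2-enoate | COC(=O)/C(C[C@H]([C@@H]1COC(C)(C)O1)OC(=O)[C@H](C)CC)=C/C(=O)SCC
F4 | step 7 | methyl 5-O-[(2R)-2-methylbutanoyl]-4-O-propanoylshikimate | CCC(=O)O[C@@H]1[C@H](O)C=C(C(=O)OC)C[C@H]1OC(=O)[C@H](C)CC
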